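**Plan**

Locants: bridgeheads C1 and C5; ring A = C1–C2(ArA)–O3–C4–C5 and ring B = C5–C6(ArB)–O7–C8–C1, with ArA = 4-hydroxy-3-methoxyphenyl and ArB = 3-hydroxy-4,5-dimethoxyphenyl. Enabling feature: without O7, ring B is a cyclobutanone C1–C8(=O)–C6(ArB)–C5 cis-fused to ring A, the [2+2] adduct of an ArB-ketene equivalent and the C1=C5 bond of a 2-ArA-2,5-dihydrofuran.
Retrosynthetic cuts: the two O–Si bonds; C8 back to C=O and O7 out (reverse Baeyer–Villiger); C1–C8 and C5–C6 (reverse [2+2]); then C1=C5 (metathesis), O3–C4 (etherification) and C1–C2 (vinyl addition) in ring A, and C6–C8 (aldehyde-to-amide homologation) in the other fragment.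
Forward order: ring A is made first as dihydrofuran 8, the four-membered carbocycle is fused on in step 9, ring B arises from it by oxygen insertion in step 10, and C8 is reduced to CH2 before desilylation.
Stereochemistry: C2 from a lipase kinetic resolution; C1 and C5 from cycloaddition on the alkene face anti to ArA (cis fusion enforced); C6 by equilibration to the exo-aryl ketone, kept by the retentive Baeyer–Villiger migration.

Key step: step 9

Remark: the target SMILES is read as the 1R,2S,5R,6S isomer (cis-fused, both aryl groups exo); aldehyde 9 is assumed to be purchasable. Both phenols are carried as triisopropylsilyl (TIPS) ethers; ArA-Si = 3-methoxy-4-(triisopropylsilyloxy)phenyl, ArB-Si = 3,4-dimethoxy-5-(triisopropylsilyloxy)phenyl. Bicyclic intermediates keep the locants C1–C8 defined above.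

**Route**

Step 1
Reactants: 1 vanillin
Product: 2 O-triisopropylsilylvanillin [3-methoxy-4-(triisopropylsilyloxy)benzaldehyde]
Conditions: iPr3SiCl, imidazole, DMF, rt
Reagents that add atoms: chlorotriisopropylsilane, CC(C)[Si](Cl)(C(C)C)C(C)C
Why: Imidazole-promoted silylation of a phenol; the TIPS aryl ether should survive the Grignard reagent, NaH, Tf2O/collidine, peracid, iBu2AlH and cold BF3·OEt2, and falls to fluoride at the end.

Step 2
Reactants: 2 O-triisopropylsilylvanillin; 3 vinylmagnesium bromide
Product: 4 rac-1-(ArA-Si)prop-2-en-1-ol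
Conditions: THF, −78 to 0 °C; aq NH4Cl
Reagents that add atoms: none
Why: Grignard 1,2-addition to an aromatic aldehyde forms C1–C2; the carbinol forms racemic and is resolved in step 3.

Step 3
Reactants: 4 rac-1-(ArA-Si)prop-2-en-1-ol
Product: 5 (S)-1-(ArA-Si)prop-2-en-1-ol
Conditions: immobilised Candida antarctica lipase B, vinyl acetate, t-BuOMe, 30 °C, stopped at about 55% conversion; chromatography on Et3N-deactivated silica
Reagents that add atoms: none
Why: Enzymatic kinetic resolution by irreversible transesterification: lipases acylate the secondary carbinol enantiomer whose large (aryl) and medium (vinyl) groups are arranged as in (R)-1-phenylethanol, so the (R)-alcohol should be esterified and the (S)-alcohol should remain in high enantiomeric purity past half conversion, which sets C2.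

Step 4
Reactants: 5 (S)-1-(ArA-Si)prop-2-en-1-ol; 6 allyl bromide
Product: 7 allyl (S)-1-(ArA-Si)prop-2-en-1-yl ether
Conditions: NaH, Bu4NI (cat.), THF, 0 °C to rt
Reagents that add atoms: none
Why: Williamson ether synthesis of the secondary alkoxide with an allylic bromide forms O3–C4 without touching the stereocenter.

Step 5
Reactants: 7 allyl (S)-1-(ArA-Si)prop-2-en-1-yl ether
Product: 8 (S)-2-(ArA-Si)-2,5-dihydrofuran
Conditions: second-generation Grubbs catalyst RuCl2(=CHPh)(PCy3)(H2IMes) (2 mol %), CH2Cl2, 40 °C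
Reagents that add atoms: none
Why: Ring-closing metathesis of a diallyl-ether-type 1,6-diene closes the five-membered ring A at C1=C5 with loss of ethene; C2 is not involved.

Step 6
Reactants: 9 3-hydroxy-4,5-dimethoxybenzaldehyde
Product: 10 3,4-dimethoxy-5-(triisopropylsilyloxy)benzaldehyde
Conditions: iPr3SiCl, imidazole, DMF, rt
Reagents that add atoms: chlorotriisopropylsilane, CC(C)[Si](Cl)(C(C)C)C(C)C
Why: Phenol silylation as in step 1, needed because a free phenol would be triflated in step 9.

Step 7
Reactants: 10 3,4-dimethoxy-5-(triisopropylsilyloxy)benzaldehyde; 11 carbon tetrabromide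
Product: 12 dibromoalkene 5-(2,2-dibromoethenyl)-1,2-dimethoxy-3-(triisopropylsilyloxy)benzene
Conditions: PPh3, Zn, CH2Cl2, rt; then 10, 0 °C to rt
Reagents that add atoms: none
Why: Ramirez dibromo-olefination (first stage of the Corey–Fuchs sequence), a Wittig reaction of Ph3P=CBr2 generated from CBr4, PPh3 and Zn, adds the carbon that becomes C8.

Step 8
Reactants: 12 dibromoalkene
Product: 15 amide 2-(ArB-Si)-N,N-dimethylacetamide, via bromoalkyne 13 (not isolated), via ynamine 14 (not isolated)
Conditions: Me2NH (40% in H2O), DMF, 60 °C, sealed vessel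
Reagents that add atoms: dimethylamine, CNC; water, O
Why: One-carbon homologation of an aldehyde to an amide through its 1,1-dibromoalkene: the amine should dehydrobrominate 12 to bromoalkyne 13 and displace bromide to give ynamine 14, whose hydration gives the arylacetamide with C8 at the carboxyl oxidation level.

Step 9
Reactants: 15 amide 2-(ArB-Si)-N,N-dimethylacetamide; 8 (S)-2-(ArA-Si)-2,5-dihydrofuran
Product: 19 cyclobutanone (1R,4S,5S,7S)-4-(ArA-Si)-7-(ArB-Si)-3-oxabicyclo[3.2.0]heptan-6-one (carbonyl carbon C8 on C1; 1S,2S,5R,6S in the locants above), via O-triflyliminium triflate 16 (not isolated), via keteniminium triflate 17 (not isolated), via cyclobutaniminium triflate 18 (not isolated)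
Conditions: Tf2O (added last), 2,4,6-collidine, ClCH2CH2Cl, −20 to 80 °C, 15 in excess; then H2O, 60 °C; then DBU (cat.), CH2Cl2, rt
Reagents that add atoms: water, O
Why: Tf2O sulfonylates the amide oxygen of 15 to give 16, collidine removes the benzylic α-proton and triflate leaves to give keteniminium ion 17, whose electrophilic sp carbon (C8) bonds to C1 of 8 while the positive charge developing at C5 is captured by the enamine-type carbon C6, giving cyclobutaniminium salt 18, which water hydrolyses to ketone 19. The closest known reaction type is the intermolecular [2+2] cycloaddition of keteniminium salts (tertiary amide, Tf2O, collidine) with unactivated cyclic cis-alkenes such as cyclopentene, arylacetamide-derived ions included. The four-membered ring is the only ring closed; it closes by a stepwise or strongly asynchronous [2+2] addition (C1–C8 first, then 4-exo collapse forming C5–C6) that is suprafacial on the alkene, so the fusion to ring A can only be cis. C1 and C5 are set by approach to the alkene face anti to ArA on the neighbouring C2 (control by the resolved center), and C6 is set thermodynamically, enamine–iminium exchange under collidine and DBU treatment of the ketone placing ArB on the convex face, trans to C4. The step needs anti facial selectivity, the C8-to-C1 orientation and attack on the alkene rather than on the arenes or O3: ArA shields the syn face; the orientation should be favoured because the aryl-bearing terminus C6 closes on C5, the alkene carbon remote from the C2 substituent, and because the reverse orientation would place positive charge at C1 next to the more electron-poor C2 (this is the least secure selectivity, and regioisomers would be separated at the ketone stage); chemoselectivity rests on the low nucleophilicity of silylated aryl ethers and on adding Tf2O last to an excess of amide.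

Step 10
Reactants: 19 cyclobutanone
Product: 20 lactone (1S,2S,5R,6S)-2-(ArA-Si)-6-(ArB-Si)-3,7-dioxabicyclo[3.3.0]octan-8-one
Conditions: mCPBA, NaHCO3, CH2Cl2, 0 °C
Reagents that add atoms: 3-chloroperoxybenzoic acid, O=C(OO)c1cccc(Cl)c1
Why: Baeyer–Villiger oxidation, rapid for a strained cyclobutanone: the benzylic C6 bearing the electron-rich aryl group should migrate in preference to C1, whose migratory aptitude is lowered by the β-oxygen O3, and it migrates with retention, so O7 is inserted between C8 and C6 with the exo aryl configuration kept.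

Step 11
Reactants: 20 lactone
Product: 21 lactol (1S,2S,5R,6S)-2-(ArA-Si)-6-(ArB-Si)-3,7-dioxabicyclo[3.3.0]octan-8-ol (both C8 anomers)
Conditions: iBu2AlH, CH2Cl2, −78 °C; aq potassium sodium tartrate
Reagents that add atoms: none
Why: Partial reduction of a γ-lactone by iBu2AlH at −78 °C stops at the aluminium hemiacetal and should give the lactol on hydrolysis; the new C8 center is inconsequential because it is removed in step 12.

Step 12
Reactants: 21 lactol
Product: 22 bis-TIPS ether (1R,2S,5R,6S)-2-(ArA-Si)-6-(ArB-Si)-3,7-dioxabicyclo[3.3.0]octane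
Conditions: Et3SiH, BF3·OEt2, CH2Cl2, −78 °C; Et3N quench at −78 °C
Reagents that add atoms: none
Why: Lewis-acid-promoted silane reduction (ionic hydrogenation) of a lactol: BF3·OEt2 ionises the C8 hemiacetal and Et3SiH delivers hydride to C8, the hemiacetal ionising at −78 °C much faster than the benzylic ethers at C2 and C6, so the four stereocenters should stay untouched.

Step 13
Reactants: 22 bis-TIPS ether
Product: 23 target 4-[(1R,2S,5R,6S)-6-(3-hydroxy-4,5-dimethoxyphenyl)-3,7-dioxabicyclo[3.3.0]octan-2-yl]-2-methoxyphenol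
Conditions: Bu4NF, AcOH, THF, 0 °C
Reagents that add atoms: none
Why: Fluoride-mediated cleavage of both aryl silyl ethers; AcOH buffering keeps the freed 4-hydroxybenzyl ether from phenoxide-driven quinone methide formation, which would endanger C2.

**Compound list**

1 | vanillin (4-hydroxy-3-methoxybenzaldehyde) | COc1cc(C=O)ccc1O | starting material
2 | 3-methoxy-4-(triisopropylsilyloxy)benzaldehyde | COc1cc(C=O)ccc1O[Si](C(C)C)(C(C)C)C(C)C | intermediate
3 | vinylmagnesium bromide | C=C[Mg]Br | starting material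
4 | rac-1-[3-methoxy-4-(triisopropylsilyloxy)phenyl]prop-2-en-1-ol | COc1cc(C(O)C=C)ccc1O[Si](C(C)C)(C(C)C)C(C)C | intermediate
5 | (S)-1-[3-methoxy-4-(triisopropylsilyloxy)phenyl]prop-2-en-1-ol | COc1cc([C@H](C=C)O)ccc1O[Si](C(C)C)(C(C)C)C(C)C | intermediate
6 | allyl bromide (3-bromoprop-1-ene) | C=CCBr | starting material
7 | allyl (S)-1-[3-methoxy-4-(triisopropylsilyloxy)phenyl]prop-2-en-1-yl ether | COc1cc([C@H](C=C)OCC=C)ccc1O[Si](C(C)C)(C(C)C)C(C)C | intermediate
8 | (S)-2-[3-methoxy-4-(triisopropylsilyloxy)phenyl]-2,5-dihydrofuran | COc1cc([C@H]2OCC=C2)ccc1O[Si](C(C)C)(C(C)C)C(C)C | intermediate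
9 | 3-hydroxy-4,5-dimethoxybenzaldehyde | COc1cc(C=O)cc(O)c1OC | starting material
10 | 3,4-dimethoxy-5-(triisopropylsilyloxy)benzaldehyde | COc1cc(C=O)cc(O[Si](C(C)C)(C(C)C)C(C)C)c1OC | intermediate
11 | carbon tetrabromide | BrC(Br)(Br)Br | starting material
12 | 5-(2,2-dibromoethenyl)-1,2-dimethoxy-3-(triisopropylsilyloxy)benzene | COc1cc(C=C(Br)Br)cc(O[Si](C(C)C)(C(C)C)C(C)C)c1OC | intermediate
13 | 5-(bromoethynyl)-1,2-dimethoxy-3-(triisopropylsilyloxy)benzene | COc1cc(C#CBr)cc(O[Si](C(C)C)(C(C)C)C(C)C)c1OC | intermediate (not isolated)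
14 | 2-[3,4-dimethoxy-5-(triisopropylsilyloxy)phenyl]-N,N-dimethylethyn-1-amine | COc1cc(C#CN(C)C)cc(O[Si](C(C)C)(C(C)C)C(C)C)c1OC | intermediate (not isolated)
15 | 2-[3,4-dimethoxy-5-(triisopropylsilyloxy)phenyl]-N,N-dimethylacetamide | COc1cc(CC(=O)N(C)C)cc(O[Si](C(C)C)(C(C)C)C(C)C)c1OC | intermediate
16 | N-{2-(ArB-Si)-1-[(trifluoromethylsulfonyl)oxy]ethylidene}-N-methylmethanaminium triflate | COc1cc(CC(OS(=O)(=O)C(F)(F)F)=[N+](C)C)cc(O[Si](C(C)C)(C(C)C)C(C)C)c1OC.[O-]S(=O)(=O)C(F)(F)F | intermediate (not isolated)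
17 | N-[2-(ArB-Si)ethenylidene]-N-methylmethanaminium triflate (keteniminium salt) | COc1cc(C=C=[N+](C)C)cc(O[Si](C(C)C)(C(C)C)C(C)C)c1OC.[O-]S(=O)(=O)C(F)(F)F | intermediate (not isolated)
18 | N-[4-(ArA-Si)-7-(ArB-Si)-3-oxabicyclo[3.2.0]heptan-6-ylidene]-N-methylmethanaminium triflate, cis-fused, four-membered ring anti to ArA, both C6 epimers | COc1cc([C@H]2OC[C@H]3[C@@H]2C(=[N+](C)C)C3c2cc(O[Si](C(C)C)(C(C)C)C(C)C)c(OC)c(OC)c2)ccc1O[Si](C(C)C)(C(C)C)C(C)C.[O-]S(=O)(=O)C(F)(F)F | intermediate (not isolated)
19 | (1R,4S,5S,7S)-4-(ArA-Si)-7-(ArB-Si)-3-oxabicyclo[3.2.0]heptan-6-one | COc1cc([C@H]2OC[C@H]3[C@@H]2C(=O)[C@@H]3c2cc(O[Si](C(C)C)(C(C)C)C(C)C)c(OC)c(OC)c2)ccc1O[Si](C(C)C)(C(C)C)C(C)C | intermediate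
20 | (1S,2S,5R,6S)-2-(ArA-Si)-6-(ArB-Si)-3,7-dioxabicyclo[3.3.0]octan-8-one | COc1cc([C@H]2OC[C@H]3[C@@H]2C(=O)O[C@@H]3c2cc(O[Si](C(C)C)(C(C)C)C(C)C)c(OC)c(OC)c2)ccc1O[Si](C(C)C)(C(C)C)C(C)C | intermediate
21 | (1S,2S,5R,6S)-2-(ArA-Si)-6-(ArB-Si)-3,7-dioxabicyclo[3.3.0]octan-8-ol, C8 anomers | COc1cc([C@H]2OC[C@H]3[C@@H]2C(O)O[C@@H]3c2cc(O[Si](C(C)C)(C(C)C)C(C)C)c(OC)c(OC)c2)ccc1O[Si](C(C)C)(C(C)C)C(C)C | intermediate
22 | (1R,2S,5R,6S)-2-(ArA-Si)-6-(ArB-Si)-3,7-dioxabicyclo[3.3.0]octane | COc1cc([C@H]2OC[C@H]3[C@@H]2CO[C@@H]3c2cc(O[Si](C(C)C)(C(C)C)C(C)C)c(OC)c(OC)c2)ccc1O[Si](C(C)C)(C(C)C)C(C)C | intermediate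
23 | 4-[(1R,2S,5R,6S)-6-(3-hydroxy-4,5-dimethoxyphenyl)-3,7-dioxabicyclo[3.3.0]octan-2-yl]-2-methoxyphenol | COc1cc([C@H]2OC[C@H]3[C@@H]2CO[C@@H]3c2cc(O)c(OC)c(OC)c2)ccc1O | target

**Step count**

Total: 13 steps. Longest linear sequence: 10 steps (steps 1–5 and 9–13, from vanillin); the amide branch is 3 steps (6–8).

**Steps most likely to fail**

Step 9. The keteniminium ion may add across C1=C5 in the reverse orientation (C8 to C5), because the two alkene carbons differ only in their allylic substituents, and it may be consumed by self-condensation before it reaches the hindered cis-alkene. The fallback sets out from alcohol 5 (with 10 and 3) and comes back at 22, replacing the cycloaddition by a radical cyclisation in which the O3–C4 ether tether dictates which carbons bond. Hydroxyl-directed epoxidation of 5 (VO(acac)2, t-BuOOH) would give (R)-(ArA-Si)(oxiran-2-yl)methanol F1; both epoxide epimers serve, since that carbon becomes a radical. Aldehyde 10 and 3 would give rac-1-(ArB-Si)prop-2-en-1-ol F2, which PBr3 should convert with allylic transposition into (E)-3-(ArB-Si)prop-2-en-1-yl bromide F3. Williamson coupling of F1 with F3 (NaH, THF, low temperature to forestall Payne rearrangement) would give epoxy ether F4. Cp2TiCl (trivalent titanium, made in the flask from Cp2TiCl2 and Zn) should open the terminal epoxide to a C1 radical carrying the titanium alkoxide on C8; 5-exo cyclisation onto the cinnamyl alkene forms C1–C5 and ring A through a chair-like transition state that places C8 trans to ArA and cis to C6. Iodine then oxidises the benzylic C6 position and the C8 alkoxide closes ring B to the exo-aryl isomer 22.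

Step 10. The bridgehead C1 may migrate instead of the benzylic C6, or the peracid may attack the electron-rich arenes. The fallback sets out from 19 and comes back at 22, replacing oxygen insertion by oxidative cleavage of the C6–C8 bond. Ketone 19 can enolise only towards the benzylic C6, so Me3SiOTf/Et3N should give the C8-trimethylsilyl enol ether F5. Ozonolysis at −78 °C (stopped at the indicator end point, then Me2S) would give the C6 aryl ketone C8 carboxylic acid F6, which is reduced at once with LiAlH4 to limit epimerisation at C5, giving the C6-epimeric diol F7. A catalytic amount of 10-camphorsulfonic acid in CH2Cl2 at 0 °C should ionise the benzylic C6 alcohol and close ring B stereoconvergently to the exo-aryl ether 22.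

Step 12. BF3·OEt2 may ionise the benzylic C2–O3 or C6–O7 bond, leading to epimerisation at C2 or reductive ring opening. The fallback sets out from lactone 20 and comes back at 22 without any Lewis acid. LiAlH4 in THF at 0 °C would give the (6S)-diol F8. Selective sulfonylation of the primary C8 hydroxyl (MsCl, Et3N, CH2Cl2, −20 °C) would give the mesylate F9, and the C6 hydroxyl should displace it on warming (SN2 at C8, retention at C6) to give 22.

**Further compounds**

F1 | step 9 | (R)-[3-methoxy-4-(triisopropylsilyloxy)phenyl](oxiran-2-yl)methanol, epoxide epimers | COc1cc([C@H](C2CO2)O)ccc1O[Si](C(C)C)(C(C)C)C(C)C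
F2 | step 9 | rac-1-[3,4-dimethoxy-5-(triisopropylsilyloxy)phenyl]prop-2-en-1-ol | COc1cc(C(O)C=C)cc(O[Si](C(C)C)(C(C)C)C(C)C)c1OC
F3 | step 9 | (E)-5-(3-bromoprop-1-en-1-yl)-1,2-dimethoxy-3-(triisopropylsilyloxy)benzene | COc1cc(/C=C/CBr)cc(O[Si](C(C)C)(C(C)C)C(C)C)c1OC
F4 | step 9 | (E)-3-(ArB-Si)prop-2-en-1-yl (R)-(ArA-Si)(oxiran-2-yl)methyl ether, epoxide epimers | COc1cc([C@H](C2CO2)OC/C=C/c2cc(O[Si](C(C)C)(C(C)C)C(C)C)c(OC)c(OC)c2)ccc1O[Si](C(C)C)(C(C)C)C(C)C
F5 | step 10 | 4-(ArA-Si)-7-(ArB-Si)-6-(trimethylsilyloxy)-3-oxabicyclo[3.2.0]hept-6-ene (C8 enol silyl ether of 19) | COc1cc([C@H]2OC[C@H]3[C@@H]2C(O[Si](C)(C)C)=C3c2cc(O[Si](C(C)C)(C(C)C)C(C)C)c(OC)c(OC)c2)ccc1O[Si](C(C)C)(C(C)C)C(C)C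
F6 | step 10 | (2S)-2-(ArA-Si)-4-[3,4-dimethoxy-5-(triisopropylsilyloxy)benzoyl]oxolane-3-carboxylic acid, 2,3-trans-3,4-cis | COc1cc([C@H]2OC[C@H](C(=O)c3cc(O[Si](C(C)C)(C(C)C)C(C)C)c(OC)c(OC)c3)[C@@H]2C(=O)O)ccc1O[Si](C(C)C)(C(C)C)C(C)C
F7 | step 10 | [(2S)-2-(ArA-Si)-4-[hydroxy(ArB-Si)methyl]oxolan-3-yl]methanol, 2,3-trans-3,4-cis, C6 epimers | COc1cc([C@H]2OC[C@H](C(O)c3cc(O[Si](C(C)C)(C(C)C)C(C)C)c(OC)c(OC)c3)[C@@H]2CO)ccc1O[Si](C(C)C)(C(C)C)C(C)C
F8 | step 12 | [(2S)-2-(ArA-Si)-4-[(S)-hydroxy(ArB-Si)methyl]oxolan-3-yl]methanol, 2,3-trans-3,4-cis | COc1cc([C@H]2OC[C@H]([C@H](O)c3cc(O[Si](C(C)C)(C(C)C)C(C)C)c(OC)c(OC)c3)[C@@H]2CO)ccc1O[Si](C(C)C)(C(C)C)C(C)C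
F9 | step 12 | primary methanesulfonate of F8 | COc1cc([C@H]2OC[C@H]([C@H](O)c3cc(O[Si](C(C)C)(C(C)C)C(C)C)c(OC)c(OC)c3)[C@@H]2COS(C)(=O)=O)ccc1O[Si](C(C)C)(C(C)C)C(C)C
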